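**Plan**
1. Retrosynthetic cuts, in order: (a) the aryl C–CH bond of the benzylidene (Mizoroki–Heck), (b) the exocyclic C3=CH2 bond (Mannich/elimination), (c) the C4–H bond (asymmetric conjugate reduction), (d) the C4–CH2Ar bond (Negishi).
2. Forward: the lactone ring is bought as 4-bromofuran-2(5H)-one; the trimethoxybenzyl group is joined at C4, the butenolide is reduced to the lactone, C3 is methylenated, and the methylene carbon is arylated last, convergently.
3. Enabling feature: the exocyclic C3=CH–Ar unit on the lactone ring is a Heck retron. Its CH carbon is the unsubstituted terminus of an α-methylene lactone (acrylate-type C=CH2), the one carbon where ArPdBr adds, and it keeps a hydrogen for syn elimination.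
4. Stereochemistry: C4 (S) comes from ligand-controlled CuH delivery to the flat butenolide in step 2 and is never enolisable afterwards; the E alkene comes from syn addition/syn elimination in step 4.
5. No protecting group or auxiliary is carried; the phenol stays free, and one event forges the bond, the trisubstituted alkene and its geometry.

Key step: step 4

Remark: which antipode of DTBM-SEGPHOS gives S at C4 is to be settled in a first run (chiral HPLC, optical rotation); the label R in step 2 stands for that antipode.

Step 1
Reactants: 1 5-(chloromethyl)-1,2,3-trimethoxybenzene (3,4,5-trimethoxybenzyl chloride); 2 4-bromofuran-2(5H)-one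
Product: 4 4-(3,4,5-trimethoxybenzyl)furan-2(5H)-one, via benzylic zinc chloride 3 (not isolated)
Conditions: 1, Zn dust, LiCl, THF, 25 °C; then 2, Pd(PPh3)4 (3 mol %), THF, 25 °C
Reagents that add atoms: zinc, [Zn] (held only in the not-isolated 3)
Why: Negishi cross-coupling: LiCl-assisted insertion of zinc into the benzylic C–Cl bond gives a mild benzylic zinc chloride, which Pd(PPh3)4 should couple at the vinylic C–Br bond of the β-bromobutenolide (a vinylogous acyl bromide) without attack on the lactone; no stereocentre is formed.

Step 2
Reactants: 4 4-(3,4,5-trimethoxybenzyl)furan-2(5H)-one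
Product: 5 (S)-4-(3,4,5-trimethoxybenzyl)dihydrofuran-2(3H)-one
Conditions: Cu(OAc)2·H2O (3 mol %), (R)-DTBM-SEGPHOS (3.3 mol %), (EtO)2MeSiH (2 equiv), t-BuOH (2 equiv), toluene, 0 °C to rt
Reagents that add atoms: none
Why: Asymmetric conjugate reduction (1,4-hydrosilylation) by bisphosphine-bound CuH, a reaction type with close precedent for β-substituted butenolides: hydride should go to one face of C4 under control of the chiral ligand and the copper enolate is protonated by t-BuOH, so the single stereocentre (S) is set by the catalyst.

Step 3
Reactants: 5 (S)-4-(3,4,5-trimethoxybenzyl)dihydrofuran-2(3H)-one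
Product: 8 (S)-3-methylene-4-(3,4,5-trimethoxybenzyl)dihydrofuran-2(3H)-one, via Mannich base 6 (not isolated), via methiodide 7 (not isolated)
Conditions: LiN(SiMe3)2, THF, −78 °C; CH2=NMe2+ I−, −78 °C to rt; MeI, MeOH, rt; NaHCO3 (aq)/CH2Cl2, rt
Reagents that add atoms: N,N-dimethylmethyleneiminium iodide, C=[N+](C)C.[I-]; iodomethane, CI (its carbon is held only in the not-isolated 7)
Why: Mannich aminomethylation of the lithium enolate (formed only at C3, attacked anti to the C4 benzyl group), N-methylation and Hofmann-type E1cB elimination should install the exocyclic methylene; C4 is not deprotonated and the transient C3 centre of 6 and 7 disappears in 8.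

Step 4
Reactants: 8 (S)-3-methylene-4-(3,4,5-trimethoxybenzyl)dihydrofuran-2(3H)-one; 9 4-bromo-2,6-dimethoxyphenol
Product: 10 (3E,4S)-3-(4-hydroxy-3,5-dimethoxybenzylidene)-4-(3,4,5-trimethoxybenzyl)dihydrofuran-2(3H)-one
Conditions: Pd(OAc)2 (5 mol %), P(o-tol)3 (12 mol %), Et3N (3 equiv), DMF, 100 °C, sealed tube, argon
Reagents that add atoms: none
Why: Mizoroki–Heck arylation: zerovalent palladium inserts into the C–Br bond of 9, ArPdBr adds syn across the exocyclic C=CH2 of 8 with the aryl group on the unsubstituted CH2 terminus and palladium on C3, and syn β-hydride elimination of a benzylic hydrogen followed by loss of HBr to Et3N closes the cycle. The closest known reaction type is the Heck arylation of α-methylene-γ-butyrolactones, which gives (E)-α-arylidene lactones. No ring is closed and no stereocentre is made; the C4 centre is a spectator because it is not enolisable and carries no palladium. The E geometry is set in the elimination, where the rotamer that keeps the aryl group away from the lactone carbonyl (towards C4) leads to the planar, doubly conjugated alkene. The step needs elimination towards the exocyclic benzylic C–H and not the ring C4–H (which would give the achiral endocyclic butenolide); the two benzylic hydrogens and the styrene-type conjugation of the product favour this, and hindered P(o-tol)3 with excess Et3N should limit re-addition of HPdBr. The phenol needs no protection, as in Heck reactions of bromophenols, because Et3N should not ionise it appreciably in DMF, so conjugate addition of phenoxide to 8 stays minor.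

**Compound list**
1 | 5-(chloromethyl)-1,2,3-trimethoxybenzene (3,4,5-trimethoxybenzyl chloride) | COc1cc(CCl)cc(OC)c1OC | starting material
2 | 4-bromofuran-2(5H)-one | O=C1C=C(Br)CO1 | starting material
3 | (3,4,5-trimethoxybenzyl)zinc chloride | COc1cc(C[Zn]Cl)cc(OC)c1OC | intermediate
4 | 4-(3,4,5-trimethoxybenzyl)furan-2(5H)-one | COc1cc(CC2=CC(=O)OC2)cc(OC)c1OC | intermediate
5 | (S)-4-(3,4,5-trimethoxybenzyl)dihydrofuran-2(3H)-one | O=C1C[C@H](Cc2cc(OC)c(OC)c(OC)c2)CO1 | intermediate
6 | (3R,4S)-3-[(dimethylamino)methyl]-4-(3,4,5-trimethoxybenzyl)dihydrofuran-2(3H)-one (trans) | CN(C)C[C@@H]1C(=O)OC[C@H]1Cc2cc(OC)c(OC)c(OC)c2 | intermediate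
7 | 1-[(3R,4S)-2-oxo-4-(3,4,5-trimethoxybenzyl)tetrahydrofuran-3-yl]-N,N,N-trimethylmethanaminium iodide | C[N+](C)(C)C[C@@H]1C(=O)OC[C@H]1Cc2cc(OC)c(OC)c(OC)c2.[I-] | intermediate
8 | (S)-3-methylene-4-(3,4,5-trimethoxybenzyl)dihydrofuran-2(3H)-one | C=C1C(=O)OC[C@H]1Cc2cc(OC)c(OC)c(OC)c2 | intermediate
9 | 4-bromo-2,6-dimethoxyphenol | COc1cc(Br)cc(OC)c1O | starting material
10 | (3E,4S)-3-(4-hydroxy-3,5-dimethoxybenzylidene)-4-(3,4,5-trimethoxybenzyl)dihydrofuran-2(3H)-one | COc1cc(/C=C2/C(=O)OC[C@H]2Cc2cc(OC)c(OC)c(OC)c2)cc(OC)c1O | target

Total step count: 4. Longest linear sequence: 4 (steps 1 to 4; 9 is bought).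

**Steps most likely to fail**

Step 4. What may go wrong: β-hydride elimination or re-addition of HPdBr towards the ring C–H, which moves the double bond into the ring and erases the stereocentre in that portion; in addition, slow oxidative addition of the electron-rich bromide. Fallback, setting out from 5 and coming back at 10: Claisen-type formylation of 5 (NaH, HCO2Et, THF) should give the hydroxymethylene lactone F1. O-Sulfonylation (TsCl, N-methylimidazole, Et3N, CH2Cl2) should give the (E)-enol tosylate F2. Suzuki–Miyaura coupling of F2 with commercial 2,6-dimethoxy-4-(4,4,5,5-tetramethyl-1,3,2-dioxaborolan-2-yl)phenol (Pd(OAc)2, SPhos, K3PO4, THF/H2O, 60 °C) makes the same aryl–CH bond with retention of alkene geometry, and no HPdBr is formed.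

Step 2. What may go wrong: insufficient facial discrimination, or migration of the ring double bond towards the benzylic position before hydride transfer. Fallback, setting out from 4 and coming back at 5: hydrogenation of 4 over Pd/C (H2, EtOAc) should give the racemic lactone F3, and preparative chromatography on a chiral stationary phase separates the S enantiomer, which is 5.

Step 1. What may go wrong: Wurtz-type homocoupling of the electron-rich benzylic zinc reagent during zinc insertion, and ring-opening or oligomerisation of the nucleophile-sensitive bromobutenolide. Fallback, setting out from 2 and coming back at 4, with the polarity of the partners reversed: stannylation of 2 ((Bu3Sn)2, Pd(PPh3)4, toluene, 80 °C) should give the stannyl butenolide F4, and Stille coupling of F4 with the benzyl chloride 1 (Pd(PPh3)4, toluene, 100 °C) gives 4.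

**Further compounds**
F1 | step 4 | (S,Z)-3-(hydroxymethylene)-4-(3,4,5-trimethoxybenzyl)dihydrofuran-2(3H)-one | O/C=C1\C(=O)OC[C@H]1Cc2cc(OC)c(OC)c(OC)c2
F2 | step 4 | (E)-[(4S)-2-oxo-4-(3,4,5-trimethoxybenzyl)dihydrofuran-3(2H)-ylidene]methyl 4-methylbenzenesulfonate | Cc1ccc(cc1)S(=O)(=O)O/C=C1/C(=O)OC[C@H]1Cc2cc(OC)c(OC)c(OC)c2
F3 | step 2 | racemic 4-(3,4,5-trimethoxybenzyl)dihydrofuran-2(3H)-one | O=C1CC(Cc2cc(OC)c(OC)c(OC)c2)CO1
F4 | step 1 | 4-(tributylstannyl)furan-2(5H)-one | CCCC[Sn](CCCC)(CCCC)C1=CC(=O)OC1
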